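Cuts, in retrosynthetic order: in ring D (the 2,2-dimethylpyran, atoms O4'–C2''–C3''=C4''–C5'–C4') the O4'–C2'' and C3''–C4'' bonds; then O1–C2 of ring C; then C2–C3 (the chalcone C=C); then the aryl–prenyl bonds at C6 and C8.
Enabling feature: ring B carries one carbon at C1' (C2 of ring C) and one at C5' (C4'' of ring D). Each is flanked by an oxygen (O2', O4'), and a local mirror plane runs through C3' and C6', so ring B is 4,6-dihydroxyisophthalaldehyde. O4'–C4'–C5'–C4'' is a masked salicylaldehyde, and ring D is the valence isomer of a vinyl ortho-quinone methide.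
Forward: rings A and B are bought. Ring A is filled by double C-prenylation, and A and B are joined by Claisen–Schmidt condensation at one of the two equivalent formyl groups. Ring C closes by oxa-Michael addition, and ring D closes last at the surviving formyl group by a three-component Petasis / amine loss / oxa-6π cascade. Two acetals are then removed.
Stereochemistry: the only stereocentre, C2 (S), is set by a cinchona thiourea catalyst in the ring C closure and is a spectator afterwards. Every later step avoids strong base.

Key step: step 7

Assumption: 4,6-dihydroxyisophthalaldehyde (5) and 2-methylprop-1-enylboronic acid (10) are taken as catalogue chemicals, and the thiourea pseudoenantiomer that leads to (2S) is chosen by trial.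

Step 1
Reactants: 1 2,4,6-trihydroxyacetophenone; 2 prenyl bromide (1-bromo-3-methylbut-2-ene)
Product: 3 2,4,6-trihydroxy-3,5-bis(3-methylbut-2-enyl)acetophenone
Conditions: 2 (2.1 equiv), KOH (2.2 equiv), H2O, 0 °C to rt
Reagents that add atoms: none
Why: Base-mediated double C-alkylation of an acylphloroglucinol (the classical C-prenylation of phloroglucinol phenoxides in water, where solvation of the oxygens disfavours O-alkylation) should fill the two equivalent free ring positions, so that ring A carries no C–H afterwards.

Step 2
Reactants: 3 2,4,6-trihydroxy-3,5-bis(3-methylbut-2-enyl)acetophenone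
Product: 4 2-hydroxy-4,6-bis(methoxymethoxy)-3,5-bis(3-methylbut-2-enyl)acetophenone
Conditions: MOMCl (2.2 equiv), K2CO3, acetone, 0 °C to rt
Reagents that add atoms: chloromethyl methyl ether (MOMCl), COCCl
Why: Williamson-type O-alkylation etherifies the 4-OH and one of the two equivalent ortho OH groups, after which the last OH is held in a strong hydrogen bond to the acetyl group and stays free for the later closure of ring C.

Step 3
Reactants: 5 4,6-dihydroxyisophthalaldehyde
Product: 6 4,6-bis(methoxymethoxy)isophthalaldehyde
Conditions: MOMCl (2.5 equiv), K2CO3, DMF, 0 °C to rt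
Reagents that add atoms: chloromethyl methyl ether (MOMCl), COCCl
Why: Williamson-type O-alkylation of both phenoxides in a dipolar aprotic solvent overcomes their hydrogen bonds to the formyl groups, the symmetry of 5 allows only one product, and the acetals keep the aldehydes electrophilic in the basic condensation that follows.

Step 4
Reactants: 4 2-hydroxy-4,6-bis(methoxymethoxy)-3,5-bis(3-methylbut-2-enyl)acetophenone; 6 4,6-bis(methoxymethoxy)isophthalaldehyde
Product: 7 (E)-3-[5-formyl-2,4-bis(methoxymethoxy)phenyl]-1-[2-hydroxy-4,6-bis(methoxymethoxy)-3,5-bis(3-methylbut-2-enyl)phenyl]prop-2-en-1-one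
Conditions: 6 (2.5 equiv, excess recovered), KOH, EtOH–H2O, 0 °C to rt; then aq. citric acid, 0 °C
Reagents that add atoms: none
Why: In this Claisen–Schmidt condensation (aldol addition, then E1cB loss of water to the conjugated E-alkene) the two formyl groups of 6 are equivalent, so no regiochemical question arises, and the excess of 6 together with the loss of one acceptor substituent after the first condensation should hold the reaction at the mono-enone.

Step 5
Reactants: 7 the formyl chalcone
Product: 8 (2S)-5'-formyl-5,7,2',4'-tetrakis(methoxymethoxy)-6,8-bis(3-methylbut-2-enyl)flavanone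
Conditions: 1-[3,5-bis(trifluoromethyl)phenyl]-3-(9-deoxy-epi-quinidin-9-yl or 9-deoxy-epi-quinin-9-yl)thiourea (10 mol %, whichever pseudoenantiomer delivers (2S)-8), toluene, 0 °C, stopped before equilibrium, unreacted 7 recycled
Reagents that add atoms: none
Why: In this bifunctional amine–thiourea catalysed intramolecular oxa-Michael addition (6-endo-trig, a mimic of chalcone isomerase) the thiourea binds the enone carbonyl, the quinuclidine activates the only free phenol, and the chiral pocket steers the oxygen to the face of the β-carbon that gives (2S), while the 5'-formyl group raises the acceptor strength of the otherwise donor-rich cinnamoyl unit and disfavours the reverse reaction.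

Step 6
Reactants: 8 the tetra-MOM formyl flavanone
Product: 9 (2S)-5'-formyl-5,4'-dihydroxy-7,2'-bis(methoxymethoxy)-6,8-bis(3-methylbut-2-enyl)flavanone
Conditions: MgBr2·OEt2 (3 equiv), CH2Cl2, 0 °C to rt; then pH 7 buffer
Reagents that add atoms: none
Why: In this chelation-directed Lewis-acid cleavage of aryl acetal ethers, magnesium can form a six-membered chelate between a carbonyl oxygen and a neighbouring aryl oxygen only at O4' (next to CHO) and at O5 (peri to C4=O), bromide removes the CH2OMe group from just these two, and with no Brønsted acid or base present the prenyl groups and C2 stay untouched.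

Step 7
Reactants: 9 the 4'-hydroxy-5'-formyl flavanone; 10 2-methylprop-1-enylboronic acid
Product: 13 (2S)-7,2'-bis-O-(methoxymethyl)euchrenone a3, via Petasis amine adduct 11 (not isolated), via vinyl ortho-quinone methide 12 (not isolated)
Conditions: 10 (1.5 equiv), Bn2NH (20 mol %), 1,4-dioxane, 70 °C, Ar
Reagents that add atoms: none
Why: Bn2NH condenses with the 5'-CHO of 9 to an iminium ion, and the neighbouring 4'-OH binds 10 as a tetracoordinate boronate that hands its 2-methylpropenyl group to the iminium carbon (Petasis borono-Mannich reaction, three components, C4''–C3'' bond), giving 11 and boric acid. On warming, 11 expels Bn2NH, pushed by the ortho 4'-OH and the para 2'-O-acetal oxygen, to give the vinyl ortho-quinone methide 12, so the amine is a traceless third component and turns over. Ring D then closes by a thermally allowed disrotatory oxa-6π electrocyclisation of the O4'=C4'–C5'=C4''–C3''=C2'' array of 12 (O4'–C2'' bond), driven by re-aromatisation of ring B, and an (E)-methide that cannot close re-adds the amine reversibly and is funnelled through the (Z)-isomer. The closest known reaction type is the secondary-amine-catalysed condensation of salicylaldehydes with alkenylboronic acids to 2H-chromenes. No stereocentre is created in 13 (the aminated carbon of 11 becomes sp2), and C2 is a spectator that should stay (S) because the amine is weak and hindered and the 7-O and 2'-O acetals block phenoxide- or quinone-methide-assisted opening of ring C. The step needs linear rather than angular annulation, secured because O4' is the only oxygen ortho to the formyl carbon, and it needs chemoselectivity, secured because only the aldehyde (not the hindered, hydrogen-bonded C4 ketone) forms an iminium ion and because no oxidant or acid is present that could attack the two ortho-prenylphenol units of ring A.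

Step 8
Reactants: 13 (2S)-7,2'-bis-O-(methoxymethyl)euchrenone a3
Product: 14 euchrenone a3
Conditions: aq. HCl (3 M)–MeOH, 40 °C, short contact time
Reagents that add atoms: none
Why: Acid-catalysed acetal exchange with methanol (standard MOM cleavage as used on prenylated polyphenols) frees O7 and O2', and the dilute acid and mild temperature should keep chroman formation from the ortho-prenylphenols and acid-induced opening of ring C slow, so C2 stays (S).

Compound list
1 | 2,4,6-trihydroxyacetophenone | CC(=O)c1c(O)cc(O)cc1O | starting material
2 | prenyl bromide (1-bromo-3-methylbut-2-ene) | CC(C)=CCBr | starting material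
3 | 2,4,6-trihydroxy-3,5-bis(3-methylbut-2-enyl)acetophenone | CC(=O)c1c(O)c(CC=C(C)C)c(O)c(CC=C(C)C)c1O | intermediate
4 | 2-hydroxy-4,6-bis(methoxymethoxy)-3,5-bis(3-methylbut-2-enyl)acetophenone | CC(=O)c1c(O)c(CC=C(C)C)c(OCOC)c(CC=C(C)C)c1OCOC | intermediate
5 | 4,6-dihydroxyisophthalaldehyde | O=Cc1cc(C=O)c(O)cc1O | starting material
6 | 4,6-bis(methoxymethoxy)isophthalaldehyde | O=Cc1cc(C=O)c(OCOC)cc1OCOC | intermediate
7 | (E)-chalcone with a 2-hydroxy-4,6-bis(MOM-oxy)-3,5-diprenylphenyl ketone part and a 5-formyl-2,4-bis(MOM-oxy)phenyl part | COCOc1c(CC=C(C)C)c(O)c(C(=O)/C=C/c2cc(C=O)c(OCOC)cc2OCOC)c(OCOC)c1CC=C(C)C | intermediate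
8 | (2S)-5'-formyl-5,7,2',4'-tetrakis(methoxymethoxy)-6,8-diprenylflavanone | CC(C)=CCc1c(OCOC)c(CC=C(C)C)c2c(c1OCOC)C(=O)C[C@@H](c1cc(C=O)c(OCOC)cc1OCOC)O2 | intermediate
9 | (2S)-5'-formyl-5,4'-dihydroxy-7,2'-bis(methoxymethoxy)-6,8-diprenylflavanone | CC(C)=CCc1c(OCOC)c(CC=C(C)C)c2c(c1O)C(=O)C[C@@H](c1cc(C=O)c(O)cc1OCOC)O2 | intermediate
10 | 2-methylprop-1-enylboronic acid | CC(C)=CB(O)O | starting material
11 | Petasis adduct: 9 with 5'-CHO replaced by CH(NBn2)–CH=CMe2, both epimers at the aminated carbon, (2S) | CC(C)=CCc1c(OCOC)c(CC=C(C)C)c2c(c1O)C(=O)C[C@@H](c1cc(C(C=C(C)C)N(Cc3ccccc3)Cc3ccccc3)c(O)cc1OCOC)O2 | intermediate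
12 | vinyl ortho-quinone methide: ring B as a cyclohexadienone with C4'=O and (Z)-C5'=CH–CH=CMe2, (2S) | CC(C)=CCc1c(OCOC)c(CC=C(C)C)c2c(c1O)C(=O)C[C@@H](C1=C/C(=C/C=C(C)C)C(=O)C=C1OCOC)O2 | intermediate
13 | (2S)-7,2'-bis-O-(methoxymethyl)euchrenone a3 | CC(C)=CCc1c(OCOC)c(CC=C(C)C)c2c(c1O)C(=O)C[C@@H](c1cc3c(cc1OCOC)OC(C)(C)C=C3)O2 | intermediate
14 | euchrenone a3, (2S) | CC(C)=CCc1c(O)c(CC=C(C)C)c2c(c1O)C(=O)C[C@@H](c1cc3c(cc1O)OC(C)(C)C=C3)O2 | target

Total step count: 8. Longest linear sequence: 7 (steps 1, 2, 4, 5, 6, 7, 8).

Steps most likely to fail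

Step 7. The alkenyl group may transfer only sluggishly from boron to a donor-rich iminium ion, and amine-promoted retro-oxa-Michael opening of ring C may erode the C2 configuration during the heating that expels the amine. The fallback sets out from 8 and comes back at 14. The aldehyde of 8 is alkenylated under non-basic Nozaki–Hiyama–Kishi conditions (1-bromo-2-methylprop-1-ene, CrCl2, cat. NiCl2, DMF, rt), which are aldehyde-selective in the presence of the C4 ketone. This gives the benzylic allylic alcohol F1 as both carbinol epimers. Dilute HCl in MeOH then removes the four acetals and ionises the doubly activated alcohol. The freed O4' closes ring D by cyclodehydration, which leads to 14 without amine or heating.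

Step 5. Facial selectivity may be poor, or enantiomeric purity may be lost because the oxa-Michael addition is reversible. The fallback sets out from 7 and comes back at 8.
- Ring C is closed without stereocontrol (NaOAc, EtOH, reflux) to the racemic flavanone F2.
- A Noyori-type transfer-hydrogenative kinetic resolution (RuCl(p-cymene)[(R,R)-TsDPEN], HCO2H–Et3N, EtOAc, rt) reduces the formyl group of both enantiomers but the C4 ketone of the (2R)-enantiomer only.
- This should give the (2S)-hydroxymethyl flavanone F3 beside the (2R,4R)-cis-diol F4, which are separated by chromatography.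
- MnO2 in CH2Cl2 re-oxidises the benzylic alcohol of F3 to 8.

Step 6. Discrimination between chelated and non-chelated acetals may be incomplete, giving mixtures of partly deprotected flavanones. The fallback sets out from 8 and comes back at 14. All four acetals are removed first (dilute HCl, MeOH, 40 °C) to give the tetrahydroxy formyl flavanone F5. The three-component ring closure with 10 is then run on unprotected F5 as the last operation, with a full equivalent of Bn2NH because the acidic 7-OH ties up part of the amine. This gives 14 directly in a protecting-group-free endgame.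

Further compounds
F1 | step 7 | (2S)-5'-(1-hydroxy-3-methylbut-2-enyl)-5,7,2',4'-tetrakis(methoxymethoxy)-6,8-diprenylflavanone, both carbinol epimers | CC(C)=CCc1c(OCOC)c(CC=C(C)C)c2c(c1OCOC)C(=O)C[C@@H](c1cc(C(O)C=C(C)C)c(OCOC)cc1OCOC)O2
F2 | step 5 | racemic 5'-formyl-5,7,2',4'-tetrakis(methoxymethoxy)-6,8-diprenylflavanone | CC(C)=CCc1c(OCOC)c(CC=C(C)C)c2c(c1OCOC)C(=O)CC(c1cc(C=O)c(OCOC)cc1OCOC)O2
F3 | step 5 | (2S)-5'-(hydroxymethyl)-5,7,2',4'-tetrakis(methoxymethoxy)-6,8-diprenylflavanone | CC(C)=CCc1c(OCOC)c(CC=C(C)C)c2c(c1OCOC)C(=O)C[C@@H](c1cc(CO)c(OCOC)cc1OCOC)O2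
F4 | step 5 | (2R,4R)-5'-(hydroxymethyl)-5,7,2',4'-tetrakis(methoxymethoxy)-6,8-diprenylflavan-4-ol | CC(C)=CCc1c(OCOC)c(CC=C(C)C)c2c(c1OCOC)[C@H](O)C[C@H](c1cc(CO)c(OCOC)cc1OCOC)O2
F5 | step 6 | (2S)-5'-formyl-5,7,2',4'-tetrahydroxy-6,8-diprenylflavanone | CC(C)=CCc1c(O)c(CC=C(C)C)c2c(c1O)C(=O)C[C@@H](c1cc(C=O)c(O)cc1O)O2
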